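## Structural features

The target, (2S,3S,6R,10E)-2-chloro-13-[5-(furan-3-ylmethyl)furan-3-yl]-3-hydroxy-6,10-dimethyltridec-10-en-4-one, is a C24 chlorinated furanoterpenoid; the chain is numbered C1–C13 as in this name. C13 ends on ring A, a 2,4-disubstituted furan whose atoms are called O1′, C2′, C3′, C4′ and C5′ here: C4′ carries C13, and C2′ carries a CH2 bridge to C3 of ring B, a second, monosubstituted furan. The chain holds an E-trisubstituted alkene (C10=C11, methyl on C10), a lone methyl stereocenter at C6 (R) that is β to the C4 ketone, and the adjacent pair C3 (S, OH, α to the ketone) and C2 (S, Cl). C2 and C3 are syn in the zigzag drawing, which is the relationship that SN2 opening of a cis-2,3-epoxide by chloride at C2 produces; C6 is insulated from them by C5H2–C4(=O), so the two stereochemical regions must each be set absolutely. Fragile groups are the two acid- and oxidant-sensitive furans with their doubly activated bridging CH2, the chlorohydrin (closes to an epoxide with base) and the α-ketol (epimerisable at C3 by enolisation). The real difficulty is twofold: the 2,4-pattern of ring A, which substitution chemistry on a 3-alkylfuran does not deliver cleanly (electrophiles prefer C5′ next to the alkyl group, metalation divides between C2′ and C5′), and the base-labile syn-chlorohydrin ketone. The feature that the key step exploits is that C5′, C4′, C13–C5 and the two methyl groups together are the skeleton of a 13-carbon methyl ketone that already contains the C10=C11 E-alkene, so that ring A can be closed onto that ketone at the C3′=C4′ carbon–carbon bond instead of being brought in as a furan.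

## Logic of the disconnections

22 ⇒ 21. The C2–Cl bond is cut and the C2–O bond of a cis-epoxide is restored. The chlorohydrin, the most base-sensitive group, then appears only in the last step, and its syn relationship follows from the cis geometry of the epoxide and one inversion. The forward step must deliver chloride to C2 (β to the ketone) and not to C3, under conditions that spare both furans.

21 ⇒ 14 + 19. The C4–C5 bond is cut between the ketone carbon and its CH2 neighbour. This separates the two stereochemical regions into a four-carbon epoxy amide and the whole furanoterpenoid chain, which carries only the C6 center. The forward step needs a C5 organometallic that adds once to the amide and does not open the epoxide.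

19 ⇒ 17 ⇒ 16 ⇒ 15. No carbon–carbon bond is cut: C4, C3, C2 and C1 are the four carbons of 15, and only C–N, C–Br and C–O bonds are exchanged. Both stereocenters come from the chiral pool by stereospecific substitutions, with retention at C3 in 16 and inversion at C3 on closure to 17. The demand is clean retention in the diazotisation and clean intramolecular displacement in the ring closure.

14 ⇒ 9 + 11. The bond between C2′ and the bridging CH2 is cut and ring A is taken back to a butenolide whose carbonyl carbon is C2′. The bis-furan with its bridge then arises in one operation, ring A becoming aromatic only when the bridge carbon arrives. The forward step requires 1,2-addition of a furylmethyl organometallic (12, made from 11) to the lactone carbonyl, in preference to deprotonation at C5′ or conjugate addition, followed by dehydration under mild acid.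

9 ⇒ 6 + 7 (key disconnection). The C3′=C4′ double bond and the O1′–C5′ ester bond are cut. Ring A is thereby reduced to a bromomethyl ketone (C5′, C4′) on the intact terpenoid chain plus a two-carbon phosphonate (C2′, C3′). The 2,4-pattern is fixed by the position of the ketone, not by any selectivity on a furan. The forward step must esterify only at the α-keto bromide and then olefinate a ketone intramolecularly.

6 ⇒ 4 ⇒ 3 ⇒ 2 ⇒ 1. The C5′–Br bond, the C5–Br bond, the two C–H bonds at C6 and C7 and the C5–O bond are removed in turn. What remains is 1, which supplies thirteen carbons and the C10=C11 geometry. The demands are methyl-side enolisation of the ketone, enantioface control in the hydrogenation of the C6=C7 allylic alcohol, and terminal-methyl selectivity in the allylic oxidation.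

11 ⇒ 10. The C–Cl bond of the bridge carbon is exchanged for C–O; the only demand is a chlorination that the furan tolerates.

## Other disconnections considered

Alternative 1: Cut the C12–C13 bond between the allylic carbon and the furylmethyl carbon, with ring A brought in as a furan; this is the plan that comes to mind first. The forward key step would be a copper-catalysed coupling of the Grignard reagent from 4-(chloromethyl)-2-(furan-3-ylmethyl)furan A1 with the allylic bromide tert-butyl{[(2R,6E)-8-bromo-2,6-dimethyloct-6-en-1-yl]oxy}dimethylsilane A2. The chosen plan is preferred on three grounds.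
- A1 itself needs a regiocontrolled 2,4-difunctionalisation of a furan and the deoxygenation of an acid-labile bis-furyl carbinol.
- A furylmethyl metal can attack an allylic halide at either allyl terminus, which puts the linear skeleton and the 10E geometry at risk.
- A2 has two reactive termini that must be told apart by protecting groups.

The chosen plan contains no allylic substitution, takes the alkene geometry unchanged from 1, and never has to functionalise a furan regioselectively.

Alternative 2: Cut C3–C4 with reversed polarity at C4. The forward key step would be the addition of lithiated 2-{(2R,6E)-9-[5-(furan-3-ylmethyl)furan-3-yl]-2,6-dimethylnon-6-en-1-yl}-1,3-dithiane A3 to (2S)-2-chloropropanal A4 to give the carbinol A5. The chosen plan is preferred on three grounds.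
- The polar Felkin–Anh (Cornforth) transition state of an α-chloro aldehyde leads to the 2,3-anti chlorohydrin, so A5 should be the 3R epimer of what is needed, and inverting a carbinol that lies between a masked ketone and a C–Cl bond is unattractive.
- A4 is volatile and configurationally labile.
- Unmasking the dithiane calls for soft electrophiles or oxidants that two furans and a trisubstituted alkene are unlikely to survive.

The chosen plan takes C2 and C3 together from 15 by stereospecific steps and forms the ketone without a masked acyl anion.

Alternative 3: Close the same C3′=C4′ bond of ring A by metathesis instead of olefination. The forward key step would be ring-closing metathesis of the diene ester 1-(furan-3-yl)but-3-en-2-yl (5E,10R)-11-bromo-6,10-dimethyl-2-methylideneundec-5-enoate A6 with the second-generation Grubbs catalyst to the butenolide A7, followed by i-Bu2AlH reduction and dehydration to 14. The chosen plan is preferred on two grounds.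
- A6 needs a 2-methylidene acid that has to be built from the terpenoid chain by additional carbon–carbon bond formations, and a furyl butenol that has to be made separately.
- The metathesis must form a trisubstituted butenolide alkene from an electron-poor 1,1-disubstituted acrylate while leaving C10=C11 untouched.

The phosphonate closure forms the same ring bond from a ketone that is already present in a commodity C13 building block, in fewer steps.

Key step: step 5

Assumption: 1 is used as the commercially available, isomerically pure (5E) material; a technical E/Z mixture would be separated first.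

## Route

Step 1
Reactants: 1 (5E)-6,10-dimethylundeca-5,9-dien-2-one ((E)-geranylacetone)
Product: 2 (5E,9E)-11-hydroxy-6,10-dimethylundeca-5,9-dien-2-one
Conditions: SeO2 (cat.), t-BuOOH, salicylic acid (cat.), CH2Cl2, rt
Reagents that add atoms: selenium dioxide O=[Se]=O (transfers the oxygen, catalytic); tert-butyl hydroperoxide CC(C)(C)OO (terminal oxidant that restores SeO2)
Why: SeO2 allylic oxidation (ene reaction, then [2,3]-sigmatropic shift) should attack the sterically most accessible terminal isopropylidene group at the methyl trans to the chain and give the E-allylic alcohol; this places oxygen on the future C5 and leaves the ketone and the C10=C11 alkene alone.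

Step 2
Reactants: 2 (5E,9E)-11-hydroxy-6,10-dimethylundeca-5,9-dien-2-one
Product: 3 (5E,10R)-11-hydroxy-6,10-dimethylundec-5-en-2-one
Conditions: Ru(OAc)2[(R)-BINAP] (1 mol %), H2 (100 atm), MeOH, 25 °C
Reagents that add atoms: none
Why: Hydroxyl-directed asymmetric hydrogenation with a BINAP–ruthenium dicarboxylate reduces only the alkene that can chelate through the allylic OH (C6=C7), not the isolated C10=C11 alkene or the ketone. The (R)-ligand is chosen by the enantioface rule of this catalyst class (the (S)-ligand turns geraniol into (R)-citronellol), which applied to this 2-methyl-2-en-1-ol predicts the 6R center; since the analogy crosses from a 3- to a 2-substituted allylic alcohol, the sense is to be confirmed on 3 and the antipodal ligand used if required.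

Step 3
Reactants: 3 (5E,10R)-11-hydroxy-6,10-dimethylundec-5-en-2-one
Product: 4 (5E,10R)-11-bromo-6,10-dimethylundec-5-en-2-one
Conditions: CBr4, PPh3, CH2Cl2, 0 °C
Reagents that add atoms: carbon tetrabromide BrC(Br)(Br)Br
Why: Appel reaction of a primary alcohol; the stereocenter is β to the reacting carbon and is not touched, and the ketone and alkene are inert to the phosphonium reagent.

Step 4
Reactants: 4 (5E,10R)-11-bromo-6,10-dimethylundec-5-en-2-one
Product: 6 (5E,10R)-1,11-dibromo-6,10-dimethylundec-5-en-2-one, via trimethylsilyl enol ether 5 (not isolated)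
Conditions: LiN(iPr)2, Me3SiCl, THF, −78 °C; then N-bromosuccinimide, −78 → 0 °C
Reagents that add atoms: N-bromosuccinimide O=C1CCC(=O)N1Br
Why: Kinetic deprotonation of a methyl ketone by the hindered amide with in situ silylation should give the terminal enol ether (future C5′), not the one toward C13, and at −78 °C the primary bromide is not attacked. Electrophilic bromination of the electron-rich silyl enol ether by N-bromosuccinimide is much faster than attack on the trisubstituted alkene under anhydrous conditions.

Step 5
Reactants: 6 (5E,10R)-1,11-dibromo-6,10-dimethylundec-5-en-2-one; 7 (diethoxyphosphoryl)acetic acid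
Product: 9 4-[(3E,8R)-9-bromo-4,8-dimethylnon-3-en-1-yl]furan-2(5H)-one, via keto phosphonoacetate ester 8 (not isolated)
Conditions: 7, K2CO3, MeCN, rt; then LiBr, Et3N, rt
Reagents that add atoms: none
Why: The potassium carboxylate of 7 displaces the α-keto bromide of 6 by SN2 and so forms the O1′–C5′ bond of ester 8; LiBr/Et3N then generates the lithium-chelated phosphonate carbanion (C3′), which adds to the C4′ ketone and collapses through the oxaphosphetane to the C3′=C4′ double bond with loss of diethyl phosphate. The closest known reaction type is the intramolecular Horner–Wadsworth–Emmons synthesis of β-substituted butenolides from α-(phosphonoacetoxy) ketones. The ring that becomes ring A is closed in the 5-exo-trig mode at a carbon–carbon bond (carbanion C3′ onto carbonyl C4′), the ring oxygen having been attached beforehand as a simple ester. No stereocenter is formed, and the five-membered ring allows only one alkene geometry. The selectivity needed is between the two C–Br bonds of 6: the bromide at C5′ is activated for SN2 by the adjacent carbonyl, whereas the bromide at chain carbon C5 is a β-branched primary halide, so the carboxylate should react at C5′ only. The 2,4-pattern of ring A is not a matter of selectivity, because C4′ and C5′ are the former ketone and bromomethyl carbons and the chain is attached to C4′ by construction. The mild amine base and lithium salt are chosen so that the ketone of 8 is olefinated before it enolises toward C13, and so that the double bond of 9 stays in conjugation; C6 has no acidic hydrogen and C10=C11 is not affected.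

Step 6
Reactants: 10 furan-3-ylmethanol
Product: 11 3-(chloromethyl)furan
Conditions: SOCl2, pyridine, Et2O, 0 °C
Reagents that add atoms: thionyl chloride O=S(Cl)Cl
Why: Chlorination through the chlorosulfite with pyridine as acid scavenger; a furan-3-ylmethyl halide ionises far less readily than its furan-2-yl isomer, so the halide should survive if it is used promptly.

Step 7
Reactants: 9 4-[(3E,8R)-9-bromo-4,8-dimethylnon-3-en-1-yl]furan-2(5H)-one; 11 3-(chloromethyl)furan
Product: 14 4-[(3E,8R)-9-bromo-4,8-dimethylnon-3-en-1-yl]-2-(furan-3-ylmethyl)furan, via (furan-3-ylmethyl)magnesium chloride 12 (not isolated), via lactol adduct 13 (not isolated)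
Conditions: 11, Mg, THF, 0 °C → rt; CeCl3, THF, −78 °C; 9, −78 °C; then aq. NH4Cl; pyridinium p-toluenesulfonate (cat.), CH2Cl2, rt
Reagents that add atoms: none
Why: Grignard 1,2-addition to the lactone carbonyl C2′ gives lactol 13; the cerium additive lowers the basicity of the reagent so that deprotonation at C5′ is suppressed, and conjugate addition is disfavoured at the fully substituted C4′. Mild acid ionises the allylic lactol hydroxyl and loss of a C5′ proton aromatises ring A (the known conversion of butenolides into 2-substituted furans); the primary bromide does not react with the organometallic at −78 °C.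

Step 8
Reactants: 15 L-threonine ((2S,3R)-2-amino-3-hydroxybutanoic acid)
Product: 16 (2S,3R)-2-bromo-3-hydroxybutanoic acid
Conditions: NaNO2, KBr, 1 M H2SO4, −5 → 0 °C
Reagents that add atoms: potassium bromide [K+].[Br-]
Why: Diazotisation of the α-amino acid; the carboxylate expels N2 to an α-lactone that bromide reopens, two inversions that amount to retention at the amino-bearing carbon (future C3).

Step 9
Reactants: 16 (2S,3R)-2-bromo-3-hydroxybutanoic acid
Product: 17 potassium (2R,3R)-3-methyloxirane-2-carboxylate
Conditions: KOH, EtOH, 0 °C → rt
Reagents that add atoms: potassium hydroxide [K+].[OH-]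
Why: Intramolecular Williamson closure: the alkoxide on future C2 displaces bromide at future C3 with inversion, which converts the syn bromohydrin into the cis-epoxide; the carboxylate salt makes the α-hydrogen non-acidic, so elimination is not expected.

Step 10
Reactants: 17 potassium (2R,3R)-3-methyloxirane-2-carboxylate; 18 N,O-dimethylhydroxylamine hydrochloride
Product: 19 (2R,3R)-N-methoxy-N,3-dimethyloxirane-2-carboxamide
Conditions: t-BuCOCl, CH2Cl2, 0 °C; then 18, N-methylmorpholine, 0 °C → rt
Reagents that add atoms: none
Why: Mixed pivalic anhydride amidation; the amine attacks the less hindered epoxy-acyl carbonyl, and neither stereocenter is involved.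

Step 11
Reactants: 14 4-[(3E,8R)-9-bromo-4,8-dimethylnon-3-en-1-yl]-2-(furan-3-ylmethyl)furan; 19 (2R,3R)-N-methoxy-N,3-dimethyloxirane-2-carboxamide
Product: 21 (3R,7E)-10-[5-(furan-3-ylmethyl)furan-3-yl]-3,7-dimethyl-1-[(2R,3R)-3-methyloxiran-2-yl]dec-7-en-1-one, via alkylmagnesium bromide 20 (not isolated)
Conditions: 14, Mg, THF, 40 °C; then 19, THF, −30 → 0 °C; aq. NH4Cl
Reagents that add atoms: none
Why: Weinreb ketone synthesis: the chelated tetrahedral adduct prevents a second addition and forms the C4–C5 bond. At low temperature the carbonyl should react before the epoxide, and the strained epoxide C–H next to the carbonyl is not readily removed, so C3 and C2 keep their configuration.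

Step 12
Reactants: 21 (3R,7E)-10-[5-(furan-3-ylmethyl)furan-3-yl]-3,7-dimethyl-1-[(2R,3R)-3-methyloxiran-2-yl]dec-7-en-1-one
Product: 22 (2S,3S,6R,10E)-2-chloro-13-[5-(furan-3-ylmethyl)furan-3-yl]-3-hydroxy-6,10-dimethyltridec-10-en-4-one
Conditions: LiCl, AcOH, THF, rt
Reagents that add atoms: lithium chloride [Li+].[Cl-]
Why: Acid-assisted SN2 opening of the α,β-epoxy ketone: chloride should attack the β-carbon C2, where displacement is not retarded by the adjacent electron-withdrawing acyl group, with inversion, while C3 keeps its oxygen and configuration, so the cis-epoxide gives the syn (2S,3S) chlorohydrin. The weakly acidic, non-basic medium should spare the furans and prevents re-closure to the epoxide or enolisation at C3.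

## Compound list

1 | (5E)-6,10-dimethylundeca-5,9-dien-2-one ((E)-geranylacetone) | C/C(=C\CCC(C)=O)CCC=C(C)C | starting material
2 | (5E,9E)-11-hydroxy-6,10-dimethylundeca-5,9-dien-2-one | C/C(=C\CCC(C)=O)CC/C=C(\C)CO | intermediate
3 | (5E,10R)-11-hydroxy-6,10-dimethylundec-5-en-2-one | C/C(=C\CCC(C)=O)CCC[C@@H](C)CO | intermediate
4 | (5E,10R)-11-bromo-6,10-dimethylundec-5-en-2-one | C/C(=C\CCC(C)=O)CCC[C@@H](C)CBr | intermediate
5 | {[(5E,10R)-11-bromo-6,10-dimethylundeca-1,5-dien-2-yl]oxy}trimethylsilane (formed in situ) | C/C(=C\CCC(=C)O[Si](C)(C)C)CCC[C@@H](C)CBr | intermediate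
6 | (5E,10R)-1,11-dibromo-6,10-dimethylundec-5-en-2-one | C/C(=C\CCC(=O)CBr)CCC[C@@H](C)CBr | intermediate
7 | (diethoxyphosphoryl)acetic acid | CCOP(=O)(CC(=O)O)OCC | starting material
8 | (5E,10R)-11-bromo-6,10-dimethyl-2-oxoundec-5-en-1-yl (diethoxyphosphoryl)acetate (formed in situ) | C/C(=C\CCC(=O)COC(=O)CP(=O)(OCC)OCC)CCC[C@@H](C)CBr | intermediate
9 | 4-[(3E,8R)-9-bromo-4,8-dimethylnon-3-en-1-yl]furan-2(5H)-one | C/C(=C\CCC1=CC(=O)OC1)CCC[C@@H](C)CBr | intermediate
10 | furan-3-ylmethanol | OCc1ccoc1 | starting material
11 | 3-(chloromethyl)furan | ClCc1ccoc1 | intermediate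
12 | (furan-3-ylmethyl)magnesium chloride (formed in situ) | Cl[Mg]Cc1ccoc1 | intermediate
13 | 4-[(3E,8R)-9-bromo-4,8-dimethylnon-3-en-1-yl]-2-(furan-3-ylmethyl)-2,5-dihydrofuran-2-ol (both epimers at the lactol carbon, formed in situ) | C/C(=C\CCC1=CC(O)(Cc2ccoc2)OC1)CCC[C@@H](C)CBr | intermediate
14 | 4-[(3E,8R)-9-bromo-4,8-dimethylnon-3-en-1-yl]-2-(furan-3-ylmethyl)furan | C/C(=C\CCc1coc(Cc2ccoc2)c1)CCC[C@@H](C)CBr | intermediate
15 | L-threonine, (2S,3R)-2-amino-3-hydroxybutanoic acid | C[C@@H](O)[C@H](N)C(=O)O | starting material
16 | (2S,3R)-2-bromo-3-hydroxybutanoic acid | C[C@@H](O)[C@H](Br)C(=O)O | intermediate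
17 | potassium (2R,3R)-3-methyloxirane-2-carboxylate | C[C@H]1O[C@H]1C(=O)[O-].[K+] | intermediate
18 | N,O-dimethylhydroxylamine hydrochloride | CNOC.Cl | starting material
19 | (2R,3R)-N-methoxy-N,3-dimethyloxirane-2-carboxamide | C[C@H]1O[C@H]1C(=O)N(C)OC | intermediate
20 | {(2R,6E)-9-[5-(furan-3-ylmethyl)furan-3-yl]-2,6-dimethylnon-6-en-1-yl}magnesium bromide (formed in situ) | C/C(=C\CCc1coc(Cc2ccoc2)c1)CCC[C@@H](C)C[Mg]Br | intermediate
21 | (3R,7E)-10-[5-(furan-3-ylmethyl)furan-3-yl]-3,7-dimethyl-1-[(2R,3R)-3-methyloxiran-2-yl]dec-7-en-1-one | C/C(=C\CCc1coc(Cc2ccoc2)c1)CCC[C@@H](C)CC(=O)[C@@H]1O[C@@H]1C | intermediate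
22 | (2S,3S,6R,10E)-2-chloro-13-[5-(furan-3-ylmethyl)furan-3-yl]-3-hydroxy-6,10-dimethyltridec-10-en-4-one | C/C(=C\CCc1coc(Cc2ccoc2)c1)CCC[C@@H](C)CC(=O)[C@H](O)[C@H](C)Cl | target

## Step count and risk

Total step count: 12. Longest linear sequence: 8 steps (steps 1, 2, 3, 4, 5, 7, 11 and 12, from 1); steps 6 and 8–10 are side branches.

Steps least certain to work:

Step 5 (key step). Under base the keto ester 8 may enolise toward C13 or C5′ and undergo acyl migration or self-condensation faster than the phosphonate adds to the ketone, and the double bond of 9 may drift out of conjugation. The fallback sets out from 6 and comes back at 9. Bromoacetic acid is alkylated with 6 (K2CO3, MeCN) to give (5E,10R)-11-bromo-6,10-dimethyl-2-oxoundec-5-en-1-yl bromoacetate F1. The C3′–C4′ bond is then closed by an intramolecular Reformatsky reaction (activated Zn, THF), in which a weakly basic zinc enolate adds to the ketone, to give 4-[(3E,8R)-9-bromo-4,8-dimethylnon-3-en-1-yl]-4-hydroxydihydrofuran-2(3H)-one F2. Dehydration with catalytic p-toluenesulfonic acid in warm toluene gives 9.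

Step 7. The reagent may deprotonate 9 at C5′ instead of adding to the carbonyl, a second equivalent may add after ring opening of the lactol salt, the halide may dimerise while 12 is formed, or the furylmethyl metal may react through its ring carbon. The fallback sets out from 9 and comes back at 14. Reduction of 9 with i-Bu2AlH (CH2Cl2, −78 °C, acidic work-up) gives 3-[(3E,8R)-9-bromo-4,8-dimethylnon-3-en-1-yl]furan F3. Iridium-catalysed C–H borylation ([Ir(OMe)(cod)]2, 4,4′-di-tert-butyl-2,2′-bipyridine, B2pin2, hexane) at the unhindered α-carbon C2′ gives 2-{4-[(3E,8R)-9-bromo-4,8-dimethylnon-3-en-1-yl]furan-2-yl}-4,4,5,5-tetramethyl-1,3,2-dioxaborolane F4. Suzuki–Miyaura coupling of this boronate with 11 (Pd(PPh3)4, K3PO4, THF/H2O) gives 14.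

Step 2. Facial discrimination may be incomplete because the substrate is a 2-methyl-substituted and not a 3-substituted allylic alcohol, and isomerisation of the allylic alcohol to the aldehyde may compete at low hydrogen pressure; an eroded C6 configuration would later appear as a diastereomer that is hard to remove. The fallback sets out from 2 and comes back at 3. Oxidation with MnO2 gives (2E,6E)-2,6-dimethyl-10-oxoundeca-2,6-dienal F5. Its activated C=C bond is reduced by an ene-reductase of the Old Yellow Enzyme class (NADPH recycled with glucose and glucose dehydrogenase), selected from a panel for the R-product, to (2R,6E)-2,6-dimethyl-10-oxoundec-6-enal F6. Aldehyde-selective reduction with NaBH(OAc)3 gives 3.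

Step 12. Chloride may attack C3 instead of C2, or the furans may degrade in the acidic medium before the opening is complete. The fallback sets out from 19 and comes back at 22. The epoxide is opened at the amide stage (LiCl, AcOH, THF), where no furan is present and a regioisomer can be removed from a small molecule, to give (2S,3S)-3-chloro-2-hydroxy-N-methoxy-N-methylbutanamide F7. Silylation (Et3SiCl, imidazole) gives (2S,3S)-3-chloro-N-methoxy-N-methyl-2-[(triethylsilyl)oxy]butanamide F8. Addition of 20 gives (2S,3S,6R,10E)-2-chloro-13-[5-(furan-3-ylmethyl)furan-3-yl]-6,10-dimethyl-3-[(triethylsilyl)oxy]tridec-10-en-4-one F9. Removal of the silyl group with AcOH/THF/H2O gives 22.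

Step 11. Homocoupling may occur during the magnesium insertion, and the magnesium salts may promote opening of the epoxide of 19 or 21 by bromide. The fallback sets out from 17 and 14 and comes back at 21. Compound 17 is converted (t-BuCOCl, then EtSH, Et3N) into S-ethyl (2R,3R)-3-methyloxirane-2-carbothioate F10. Zinc is inserted into 14 (Zn dust, LiCl, THF) to give {(2R,6E)-9-[5-(furan-3-ylmethyl)furan-3-yl]-2,6-dimethylnon-6-en-1-yl}zinc bromide F11. Fukuyama coupling of the two (PdCl2(PPh3)2 cat., THF/toluene, rt) gives 21 under neutral conditions.

## Further compounds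

F1 | step 5 | (5E,10R)-11-bromo-6,10-dimethyl-2-oxoundec-5-en-1-yl bromoacetate | C/C(=C\CCC(=O)COC(=O)CBr)CCC[C@@H](C)CBr
F2 | step 5 | 4-[(3E,8R)-9-bromo-4,8-dimethylnon-3-en-1-yl]-4-hydroxydihydrofuran-2(3H)-one (both epimers at the carbinol carbon) | C/C(=C\CCC1(O)CC(=O)OC1)CCC[C@@H](C)CBr
F3 | step 7 | 3-[(3E,8R)-9-bromo-4,8-dimethylnon-3-en-1-yl]furan | C/C(=C\CCc1ccoc1)CCC[C@@H](C)CBr
F4 | step 7 | 2-{4-[(3E,8R)-9-bromo-4,8-dimethylnon-3-en-1-yl]furan-2-yl}-4,4,5,5-tetramethyl-1,3,2-dioxaborolane | C/C(=C\CCc1coc(B2OC(C)(C)C(C)(C)O2)c1)CCC[C@@H](C)CBr
F5 | step 2 | (2E,6E)-2,6-dimethyl-10-oxoundeca-2,6-dienal | C/C(=C\CCC(C)=O)CC/C=C(\C)C=O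
F6 | step 2 | (2R,6E)-2,6-dimethyl-10-oxoundec-6-enal | C/C(=C\CCC(C)=O)CCC[C@@H](C)C=O
F7 | step 12 | (2S,3S)-3-chloro-2-hydroxy-N-methoxy-N-methylbutanamide | CON(C)C(=O)[C@H](O)[C@H](C)Cl
F8 | step 12 | (2S,3S)-3-chloro-N-methoxy-N-methyl-2-[(triethylsilyl)oxy]butanamide | CON(C)C(=O)[C@H](O[Si](CC)(CC)CC)[C@H](C)Cl
F9 | step 12 | (2S,3S,6R,10E)-2-chloro-13-[5-(furan-3-ylmethyl)furan-3-yl]-6,10-dimethyl-3-[(triethylsilyl)oxy]tridec-10-en-4-one | C/C(=C\CCc1coc(Cc2ccoc2)c1)CCC[C@@H](C)CC(=O)[C@H](O[Si](CC)(CC)CC)[C@H](C)Cl
F10 | step 11 | S-ethyl (2R,3R)-3-methyloxirane-2-carbothioate | C[C@H]1O[C@H]1C(=O)SCC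
F11 | step 11 | {(2R,6E)-9-[5-(furan-3-ylmethyl)furan-3-yl]-2,6-dimethylnon-6-en-1-yl}zinc bromide | C/C(=C\CCc1coc(Cc2ccoc2)c1)CCC[C@@H](C)C[Zn]Br
A1 | alternative 1 | 4-(chloromethyl)-2-(furan-3-ylmethyl)furan | ClCc1coc(Cc2ccoc2)c1
A2 | alternative 1 | tert-butyl{[(2R,6E)-8-bromo-2,6-dimethyloct-6-en-1-yl]oxy}dimethylsilane | C/C(=C\CBr)CCC[C@@H](C)CO[Si](C)(C)C(C)(C)C
A3 | alternative 2 | 2-{(2R,6E)-9-[5-(furan-3-ylmethyl)furan-3-yl]-2,6-dimethylnon-6-en-1-yl}-1,3-dithiane | C/C(=C\CCc1coc(Cc2ccoc2)c1)CCC[C@@H](C)CC1SCCCS1
A4 | alternative 2 | (2S)-2-chloropropanal | C[C@H](Cl)C=O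
A5 | alternative 2 | (1R,2S)-2-chloro-1-(2-{(2R,6E)-9-[5-(furan-3-ylmethyl)furan-3-yl]-2,6-dimethylnon-6-en-1-yl}-1,3-dithian-2-yl)propan-1-ol | C/C(=C\CCc1coc(Cc2ccoc2)c1)CCC[C@@H](C)CC1(SCCCS1)[C@@H](O)[C@H](C)Cl
A6 | alternative 3 | 1-(furan-3-yl)but-3-en-2-yl (5E,10R)-11-bromo-6,10-dimethyl-2-methylideneundec-5-enoate (either configuration at the carbinol carbon) | C=CC(Cc1ccoc1)OC(=O)C(=C)CC/C=C(\C)CCC[C@@H](C)CBr
A7 | alternative 3 | 3-[(3E,8R)-9-bromo-4,8-dimethylnon-3-en-1-yl]-5-(furan-3-ylmethyl)furan-2(5H)-one (either configuration at the ring carbinol carbon) | C/C(=C\CCC1=CC(Cc2ccoc2)OC1=O)CCC[C@@H](C)CBr
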